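# Macrocarpal H (16): synthesis plan from (−)-elemol

## The problem

- Macrocarpal H (16) is β-eudesmol, a trans-decalin. Ring A is C1–C5 and C10; ring B is C5–C10. It has the axial methyl C14 on C10, the exocyclic methylene C4=C15, and the equatorial 2-hydroxypropan-2-yl group (C11) on C7. On C1, equatorial and β, it carries a 3-methyl-1-arylbutyl chain (C1'–C5'). The arene (ring C) is a hexasubstituted 2,4,6-trihydroxyisophthalaldehyde.
- The hard part is the row C1'–C1–C10: a benzylic methine between two ortho oxygens, a ring methine, and a quaternary carbon. A reaction that forms C1–C1' must join a secondary benzylic carbon to a neopentyl ring position on the β face, the face of C14. Reagents reach C1 of a finished decalin from the α face.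
- C5, C7 and C10 are ring stereocentres that relay to each other. C1 can be set from them: it is equatorial, and epimerisable while C1' is a carbonyl carbon. C1' lies outside the rings and can be controlled only through C1.
- C4=C15 moves into the ring with acid and C11–OH ionises with acid. Strong Lewis or Brønsted acids are therefore excluded late in the route, and hydrogenation is excluded once the alkene is present.
- First enabling feature: ring B, with the two-carbon branch C1–C1' on C10 and the branch C3–C4–C15 on C5, is the skeleton of a 1-vinyl-2-isopropenylcyclohexane. The C1–C1' bond can therefore be bought rather than made.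
- Second enabling feature, which makes the key step possible: C1' is bound to a ring C carbon whose two ortho carbons both carry oxygen, so C1' can be the methide carbon of an ortho-quinone methide.
- The neighbour C1 carries three groups of very different size: H, the methylene C2, and the quaternary C10. Allylic 1,3-strain should fix one rotamer and open one face of C1'.

## Retrosynthesis

**16 ⇒ 15 ⇒ 14 ⇒ 13.** The three phenols are masked as methyl ethers, and the two ring C–CHO bonds are cut back through C–Br to C–H. Formyl groups carried earlier would not survive the organometallic chemistry at C1'. Introducing them by electrophilic formylation would need the acids that C4=C15 and C11–OH do not tolerate. The precursor 13 has a symmetric, electron-rich ring C with two equivalent free positions. The forward steps must stay neutral or basic: bromination, bromine–lithium exchange, and thiolate demethylation.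

**13 ⇒ 12 ⇒ 5 + 7 (through 11).** The bonds C1'–ring C and C1'–C2' are cut. The neighbouring bond C1–C1' is deliberately kept.
- Cutting C1–C1' would force a coupling at the neopentyl carbon from the hindered face.
- The two bonds chosen are made at an aldehyde carbon that projects outwards from C1.
- The precursors are aldehyde 5 (sixteen carbons, no arene), the simple aryl carbamate 7, and an isobutyl nucleophile.
- The forward reaction must join the three parts in one flask through methide 11 and set C1' from C1 alone.

**5 ⇒ 4.** Ring A is opened at C1–C2.
- C1 is α to the formyl carbon C1', so it is a natural nucleophile. C2 is a primary carbon that can carry a leaving group.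
- Opening at C2–C3 or C3–C4 would give no such polarity.
- Opening at C1–C10 or C4–C5 would destroy stereocentres.
- Compound 4 is monocyclic, and its two side chains sit trans-diequatorial on ring B. The forward alkylation must close a six-membered ring and leave the formyl group equatorial.

**4 ⇒ 3 ⇒ 2 ⇒ 1.**
- The aldehyde C1' goes back to the terminal carbon of a vinyl group on C10.
- The tosylate goes back to a primary alcohol.
- C2–C3 is cut as the bond of a carbonyl-ene reaction between the isopropenyl group and a one-carbon enophile.
- This cut accounts for C4=C15. The ene reaction moves the double bond from C3=C4 to C4=C15 regiospecifically, so no late olefination or elimination is needed.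
- What remains is (−)-elemol 1, which already holds C5, C7, C10 and the C1–C1' bond.
- The forward steps need chemoselectivity between a monosubstituted and a 1,1-disubstituted alkene, once in each direction.

**7 ⇒ 6.** The O–C(=O) bond is cut. The carbamate on 3,5-dimethoxyphenol 6 serves in turn as directing group for lithiation, as migrating acyl group, and as leaving group for methide formation. No other handle is needed on ring C.

## Roads not taken

**Alternative 1:** the biogenetic cut, and the most obvious one. C1–C1' and C5–C10 are cut together.
- Forward key step: the isobutyl-substituted ortho-quinone methide A1 is attacked by the C1=C10 alkene of the ten-membered dienol (+)-hedycaryol A2. The C10 cation closes across the ring onto C5, and the C4 cation loses a proton from C15.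
- A2 is a heat- and acid-labile medium ring that would need a long synthesis. On warming it rearranges by a Cope reaction to 1.
- The phenolic oxygen of A1 can close a chroman on either alkene in place of the carbon cascade.
- The C4 cation can lose three different protons.
- Nothing controls the face of A1, so C1' is left open.
- The chosen plan starts from the stable Cope isomer 1, fixes the alkene position by a pericyclic step, and sets C1' by substrate control.

**Alternative 2:** C1–C1' is cut on a finished decalin.
- Forward key step: the silyl dienol ether A3 is alkylated at its γ-carbon C1 by the benzylic cation released from alcohol A4 with a Lewis acid.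
- The bond forms at the neopentyl position from the α face, anti to C14. That gives the axial epimer and calls for later epimerisation.
- The open transition state gives no handle on C1' unless a stoichiometric chiral auxiliary is placed on ring C.
- Enone reduction and methylenation of C4 must follow.
- The chosen plan avoids this bond formation and needs neither correction nor olefination.

**Alternative 3:** the same starting material 1, read the other way, with the vinyl group taken as C1=C2.
- Forward: terminal oxidation gives aldehyde A5. C1 is alkylated with an isopentyl benzylic electrophile. A carbonyl-ene closure of the C2 aldehyde onto the isopropenyl group then gives the 2-hydroxy compound A6.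
- C1–C1' must still be made next to C10.
- C1 and C1' would both be set in an open-chain step.
- The superfluous C2 hydroxyl group costs a two-step radical deoxygenation.
- In the chosen reading the oxygen sits on C1', where it is used, and C2 arrives without oxygen to remove.

Key step: step 6

Remark on the chemistry: commercial (−)-elemol is taken to be the (1R,3S,4S) enantiomer drawn as 1, the one that corresponds to natural β-eudesmol. Terpene carbons keep their eudesmane numbers throughout, also in the monocyclic compounds 1–4.

## Steps

Step 1
Reactants: 1 (−)-elemol, 2-[(1R,3S,4S)-4-ethenyl-4-methyl-3-(prop-1-en-2-yl)cyclohexyl]propan-2-ol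
Product: 2 2-[(1R,3S,4S)-4-ethenyl-3-(4-hydroxybut-1-en-2-yl)-4-methylcyclohexyl]propan-2-ol
Conditions: (CH2O)n, Me2AlCl (3 equiv), CH2Cl2, −78 → 0 °C; cold dilute aq HCl
Reagents that add atoms: formaldehyde (from paraformaldehyde) C=O
Why: Lewis-acid-promoted carbonyl-ene reaction; the 1,1-disubstituted isopropenyl alkene is the only good ene partner (the vinyl group on C10 is monosubstituted and has no allylic hydrogen), the C2–C3 bond forms at its CH2 terminus and the hydrogen leaves from the methyl group, so C4=C15 appears regiospecifically. Me2AlCl scavenges protons and holds C11–OH as an aluminium alkoxide; no stereocentre is formed.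

Step 2
Reactants: 2 2-[(1R,3S,4S)-4-ethenyl-3-(4-hydroxybut-1-en-2-yl)-4-methylcyclohexyl]propan-2-ol
Product: 3 3-[(1S,2S,5R)-2-ethenyl-5-(2-hydroxypropan-2-yl)-2-methylcyclohexyl]but-3-en-1-yl 4-methylbenzenesulfonate
Conditions: TsCl, Et3N, DMAP (cat.), CH2Cl2, 0 °C
Reagents that add atoms: 4-methylbenzenesulfonyl chloride Cc1ccc(cc1)S(=O)(=O)Cl
Why: Selective sulfonylation of the primary alcohol; the tertiary C11–OH is too hindered to react under these conditions.

Step 3
Reactants: 3 3-[(1S,2S,5R)-2-ethenyl-5-(2-hydroxypropan-2-yl)-2-methylcyclohexyl]but-3-en-1-yl 4-methylbenzenesulfonate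
Product: 4 3-[(1S,2S,5R)-5-(2-hydroxypropan-2-yl)-2-methyl-2-(2-oxoethyl)cyclohexyl]but-3-en-1-yl 4-methylbenzenesulfonate
Conditions: PdCl2(PhCN)2 (cat.), CuCl2·2H2O (cat.), AgNO2 (cat.), O2 (1 atm), t-BuOH/MeNO2 15:1, rt
Reagents that add atoms: dioxygen O=O
Why: Nitrite-modified, aldehyde-selective Wacker oxidation; the quaternary allylic carbon C10 steers the oxygen to the terminal carbon C1', a behaviour established for vinyl groups on quaternary carbon. The 1,1-disubstituted C4=C15 alkene, the tosylate and the tertiary alcohol are not substrates, and no stereocentre is touched.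

Step 4
Reactants: 4 3-[(1S,2S,5R)-5-(2-hydroxypropan-2-yl)-2-methyl-2-(2-oxoethyl)cyclohexyl]but-3-en-1-yl 4-methylbenzenesulfonate
Product: 5 1β-formyl-β-eudesmol, 11-hydroxyeudesm-4(15)-ene-1β-carbaldehyde (H-5α, H-7α, CH3-10β, CHO equatorial)
Conditions: KOt-Bu (2.2 equiv), THF/t-BuOH, high dilution, 0 °C → rt; aq NH4Cl
Reagents that add atoms: none
Why: Intramolecular alkylation of an aldehyde enolate (6-exo-tet); the two side chains are trans-diequatorial on ring B, so ring A closes as the second chair of a trans-decalin, and O-alkylation would need an eight-membered ring. C1 is the new stereocentre: it stays enolisable under the conditions and should settle with the formyl group equatorial (β); protonation of the exocyclic enolate from the α face, away from the axial C14 methyl group, leads to the same epimer.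

Step 5
Reactants: 6 3,5-dimethoxyphenol
Product: 7 3,5-dimethoxyphenyl N,N-diethylcarbamate
Conditions: NaH, ClC(O)NEt2, THF, 0 °C → rt
Reagents that add atoms: N,N-diethylcarbamoyl chloride CCN(CC)C(=O)Cl
Why: O-carbamoylation of a phenoxide; the carbamate is the directing, migrating and leaving group of step 6.

Step 6
Reactants: 5 1β-formyl-β-eudesmol; 7 3,5-dimethoxyphenyl N,N-diethylcarbamate
Product: 12 2-[(1S)-1-(11-hydroxyeudesm-4(15)-en-1β-yl)-3-methylbutyl]-3,5-dimethoxyphenol, via aryllithium 8 (not isolated), via benzylic alkoxide 9 (not isolated), via benzylic carbamate phenoxide 10 (not isolated), via ortho-quinone methide 11 (not isolated)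
Conditions: 7 (2.2 equiv), s-BuLi, TMEDA, THF, −78 °C; 5, −78 °C → rt; then CuBr·SMe2 (10 mol %), i-BuMgBr (5 equiv), −78 → 0 °C; aq NH4Cl
Reagents that add atoms: isobutylmagnesium bromide CC(C)C[Mg]Br
Why: Directed ortho-metalation of 7 between the carbamate and a methoxy group gives 8, which adds to the aldehyde of 5 to give 9 (both C1' epimers, of no consequence), and on warming the carbamoyl group moves from the phenolic to the benzylic oxygen to give 10. The lithium phenoxide 10 should persist, whereas exchange to magnesium on addition of i-BuMgBr should expel diethylcarbamate and release methide 11, which is taken up at once at C1' by the copper-activated isobutyl nucleophile with rearomatisation of ring C. The closest known reaction type is the anionic generation of ortho-quinone methides from O-acylated ortho-hydroxybenzyl alkoxides followed by 1,4-addition of Grignard reagents, and the metalation and acyl transfer are standard carbamate chemistry. No ring is closed; two C–C bonds (C1'–ring C and C1'–C2') are made at a carbon that was already attached to C1 in 1. The one new stereocentre, C1', is controlled by C1: in 11 allylic 1,3-strain with the oxygen-bearing ortho carbon of ring C turns C1–H into the methide plane, so the quaternary C10 and the methylene C2 stand on opposite faces and the nucleophile enters anti to C10, which gives (1'S). The outcome does not depend on the methide geometry or on the configuration of 9 and 10, because both ortho positions carry oxygen and the centre is created only in the addition. The step needs alkyl transfer to win over β-hydride transfer and over tautomerisation of 11 to the styrene, which catalytic copper, low temperature and an excess of nucleophile already present when 11 is released should secure. C4=C15 and the C11 alkoxide are inert.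

Step 7
Reactants: 12 2-[(1S)-1-(11-hydroxyeudesm-4(15)-en-1β-yl)-3-methylbutyl]-3,5-dimethoxyphenol
Product: 13 1β-[(1S)-3-methyl-1-(2,4,6-trimethoxyphenyl)butyl]eudesm-4(15)-en-11-ol
Conditions: MeI, K2CO3, DMF, rt
Reagents that add atoms: iodomethane CI
Why: Williamson ether synthesis on the only acidic hydroxyl group; it removes the phenolic proton before the lithium chemistry and makes ring C symmetric. The tertiary alcohol is not alkylated by carbonate and MeI.

Step 8
Reactants: 13 1β-[(1S)-3-methyl-1-(2,4,6-trimethoxyphenyl)butyl]eudesm-4(15)-en-11-ol
Product: 14 1β-[(1S)-1-(3,5-dibromo-2,4,6-trimethoxyphenyl)-3-methylbutyl]eudesm-4(15)-en-11-ol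
Conditions: NBS (2.05 equiv), MeCN, −20 → 0 °C, dark
Reagents that add atoms: N-bromosuccinimide O=C1CCC(=O)N1Br
Why: Electrophilic aromatic bromination; the two free positions of ring C are equivalent and each is activated by three alkoxy groups, so the arene should outrun the 1,1-disubstituted alkene. A polar solvent, low temperature and exclusion of light suppress radical allylic bromination.

Step 9
Reactants: 14 1β-[(1S)-1-(3,5-dibromo-2,4,6-trimethoxyphenyl)-3-methylbutyl]eudesm-4(15)-en-11-ol
Product: 15 5-[(1S)-1-(11-hydroxyeudesm-4(15)-en-1β-yl)-3-methylbutyl]-2,4,6-trimethoxybenzene-1,3-dicarbaldehyde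
Conditions: t-BuLi (5.5 equiv), Et2O/THF, −78 °C; DMF, −78 °C → rt; H2O
Reagents that add atoms: N,N-dimethylformamide CN(C)C=O
Why: Twofold bromine–lithium exchange followed by formylation with DMF (Bouveault aldehyde synthesis); the first equivalent of base is consumed by C11–OH and each lithiated position is stabilised by two flanking methoxy groups. The acid-free conditions leave C4=C15 and C11–O untouched.

Step 10
Reactants: 15 5-[(1S)-1-(11-hydroxyeudesm-4(15)-en-1β-yl)-3-methylbutyl]-2,4,6-trimethoxybenzene-1,3-dicarbaldehyde
Product: 16 macrocarpal H, 5-[(1S)-1-(11-hydroxyeudesm-4(15)-en-1β-yl)-3-methylbutyl]-2,4,6-trihydroxybenzene-1,3-dicarbaldehyde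
Conditions: EtSNa (excess), DMF, 110 °C; then 1 M HCl, 0 °C
Reagents that add atoms: none
Why: Nucleophilic (SN2) demethylation of aryl methyl ethers by thiolate; every methoxy group is ortho to at least one formyl group, so each phenoxide is a stabilised leaving group. The basic medium spares the exocyclic alkene, the tertiary alcohol and all five stereocentres, and the aldehydes cannot enolise.

## Compound list

1 | (−)-elemol | CC(=C)[C@@H]1C[C@@H](CC[C@@]1(C)C=C)C(C)(C)O | starting material
2 | ene product, primary homoallylic alcohol | OCCC(=C)[C@@H]1C[C@@H](CC[C@@]1(C)C=C)C(C)(C)O | intermediate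
3 | primary tosylate | Cc1ccc(cc1)S(=O)(=O)OCCC(=C)[C@@H]1C[C@@H](CC[C@@]1(C)C=C)C(C)(C)O | intermediate
4 | tosyloxy aldehyde | Cc1ccc(cc1)S(=O)(=O)OCCC(=C)[C@@H]1C[C@@H](CC[C@@]1(C)CC=O)C(C)(C)O | intermediate
5 | 1β-formyl-β-eudesmol | C=C1CC[C@@H](C=O)[C@]2(C)CC[C@@H](C(C)(C)O)C[C@@H]12 | intermediate
6 | 3,5-dimethoxyphenol | COc1cc(O)cc(OC)c1 | starting material
7 | 3,5-dimethoxyphenyl N,N-diethylcarbamate | CCN(CC)C(=O)Oc1cc(OC)cc(OC)c1 | intermediate
8 | 2-lithio-3,5-dimethoxyphenyl N,N-diethylcarbamate | [Li]c1c(OC)cc(OC)cc1OC(=O)N(CC)CC | intermediate
9 | benzylic alkoxide adduct, drawn as the diol, both C1' epimers | C=C1CC[C@@H](C(O)c3c(OC)cc(OC)cc3OC(=O)N(CC)CC)[C@]2(C)CC[C@@H](C(C)(C)O)C[C@@H]12 | intermediate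
10 | benzylic carbamate phenoxide, drawn as the phenol, both C1' epimers | C=C1CC[C@@H](C(OC(=O)N(CC)CC)c3c(O)cc(OC)cc3OC)[C@]2(C)CC[C@@H](C(C)(C)O)C[C@@H]12 | intermediate
11 | ortho-quinone methide with the terpene on the methide carbon C1' | C=C1CC[C@@H](C=C3C(=O)C=C(OC)C=C3OC)[C@]2(C)CC[C@@H](C(C)(C)O)C[C@@H]12 | intermediate
12 | (1'S)-dimethoxyphenol | C=C1CC[C@@H]([C@H](CC(C)C)c3c(O)cc(OC)cc3OC)[C@]2(C)CC[C@@H](C(C)(C)O)C[C@@H]12 | intermediate
13 | trimethyl ether | C=C1CC[C@@H]([C@H](CC(C)C)c3c(OC)cc(OC)cc3OC)[C@]2(C)CC[C@@H](C(C)(C)O)C[C@@H]12 | intermediate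
14 | dibromide | C=C1CC[C@@H]([C@H](CC(C)C)c3c(OC)c(Br)c(OC)c(Br)c3OC)[C@]2(C)CC[C@@H](C(C)(C)O)C[C@@H]12 | intermediate
15 | macrocarpal H tri-O-methyl ether | C=C1CC[C@@H]([C@H](CC(C)C)c3c(OC)c(C=O)c(OC)c(C=O)c3OC)[C@]2(C)CC[C@@H](C(C)(C)O)C[C@@H]12 | intermediate
16 | macrocarpal H | C=C1CC[C@@H]([C@H](CC(C)C)c2c(O)c(C=O)c(O)c(C=O)c2O)[C@]2(C)CC[C@@H](C(C)(C)O)C[C@@H]12 | target

## Step count and least certain steps

Total step count: 10.
Longest linear sequence: 9 (steps 1–4 and 6–10, from 1 to 16). Step 5 is the one-step side branch.

**Step 6 (key step).**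
- Possible failures:
  - transfer of a β-hydrogen from the isobutyl metal to C1', giving reduction in place of alkylation;
  - base-induced tautomerisation of the methide by loss of the C1 hydrogen;
  - slow addition of the doubly ortho-substituted aryllithium to the hindered aldehyde, with competing enolisation;
  - incomplete facial selectivity if the rotamer control by allylic strain is weaker than expected.
- Fallback, from 5 and 6, back at 12. The C1'–ring C bond is made by electrophilic substitution of the free phenol, not by an aryl anion. Acid-catalysed three-component condensation of 5, 6 and 1H-benzotriazole gives the storable methide precursor 2-[(benzotriazol-1-yl)(11-hydroxyeudesm-4(15)-en-1β-yl)methyl]-3,5-dimethoxyphenol F1. The stoichiometric cuprate i-Bu2CuLi, used without free Grignard reagent, then expels benzotriazolide and adds the isobutyl group to give 12. Substitution para to the hydroxyl group would be harmless, because step 7 makes ring C symmetric.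

**Step 3.**
- Possible failures: divalent palladium may bind the 1,5-diene (C1'=C1 and C4=C15) as a chelate and start a carbocyclisation or an allylic activation in place of the oxidation. Some Markovnikov oxidation to the methyl ketone is also possible.
- Fallback, from 3, back at 4. RhCl(PPh3)3-catalysed hydroboration with catecholborane prefers the monosubstituted alkene. Buffered perborate oxidation then gives the primary alcohol 3-[(1S,2S,5R)-2-(2-hydroxyethyl)-5-(2-hydroxypropan-2-yl)-2-methylcyclohexyl]but-3-en-1-yl 4-methylbenzenesulfonate F2. Dess–Martin oxidation of F2 gives 4.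

**Step 4.**
- Possible failures: elimination of the homoallylic tosylate to the 1,3-diene, intermolecular aldol reaction, or only a modest equatorial preference of the small formyl group at C1.
- Fallback, from 3, back at 5, replacing steps 3 and 4. Ring A is closed by a radical in place of an enolate.
  - Finkelstein exchange with NaI gives the iodide 2-[(1R,3S,4S)-4-ethenyl-3-(4-iodobut-1-en-2-yl)-4-methylcyclohexyl]propan-2-ol F3.
  - A Bu3SnH chain run under air generates the primary C2 radical. It should add 6-exo to C1 of the vinyl group through a chair, with the new CH2 radical equatorial, and is trapped by oxygen to give 1β-(hydroxymethyl)-β-eudesmol F4.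
  - Dess–Martin oxidation of F4 gives 5.

**Step 8.**
- Possible failures: attack of the bromine source on C4=C15 (addition or allylic bromination) in competition with the second aromatic bromination. The following fourfold-anionic exchange in step 9 may also stall.
- Fallback, from 13, back at 15, bypassing 14. Ring C is formylated by C–H lithiation, not by halogenation.
  - n-BuLi/TMEDA deprotonates the position between two methoxy groups, and DMF gives the monoaldehyde 3-[(1S)-1-(11-hydroxyeudesm-4(15)-en-1β-yl)-3-methylbutyl]-2,4,6-trimethoxybenzaldehyde F5.
  - The aldehyde is protected in the flask as its α-amino alkoxide with lithium N,N,N'-trimethylethylenediamide.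
  - A second lithiation and DMF quench give 15.

**Step 10.**
- Possible failures: stalling after one or two demethylations as negative charge builds up on ring C, or loss of a formyl group during prolonged heating with thiolate.
- Fallback, from 5, back at 16. The methyl ethers are replaced by acetal ethers that leave under mild acid.
  - 3,5-Bis(methoxymethoxy)phenol F6, from twofold protection of phloroglucinol, is converted into its N,N-diethylcarbamate F7.
  - F7 is joined with 5 and the isobutyl nucleophile as in step 6 to give the phenol F8.
  - MOMCl and i-Pr2NEt give the tris(methoxymethyl) ether F9.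
  - Bromination gives the dibromide F10.
  - Exchange and DMF give the dialdehyde F11.
  - Dilute HCl in MeOH at rt releases 16.

## Further compounds

F1 | step 6 | 2-[(benzotriazol-1-yl)(11-hydroxyeudesm-4(15)-en-1β-yl)methyl]-3,5-dimethoxyphenol | C=C1CC[C@@H](C(n3nnc4ccccc34)c3c(O)cc(OC)cc3OC)[C@]2(C)CC[C@@H](C(C)(C)O)C[C@@H]12
F2 | step 3 | 3-[(1S,2S,5R)-2-(2-hydroxyethyl)-5-(2-hydroxypropan-2-yl)-2-methylcyclohexyl]but-3-en-1-yl 4-methylbenzenesulfonate | Cc1ccc(cc1)S(=O)(=O)OCCC(=C)[C@@H]1C[C@@H](CC[C@@]1(C)CCO)C(C)(C)O
F3 | step 4 | 2-[(1R,3S,4S)-4-ethenyl-3-(4-iodobut-1-en-2-yl)-4-methylcyclohexyl]propan-2-ol | ICCC(=C)[C@@H]1C[C@@H](CC[C@@]1(C)C=C)C(C)(C)O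
F4 | step 4 | 1β-(hydroxymethyl)-β-eudesmol | C=C1CC[C@@H](CO)[C@]2(C)CC[C@@H](C(C)(C)O)C[C@@H]12
F5 | step 8 | 3-[(1S)-1-(11-hydroxyeudesm-4(15)-en-1β-yl)-3-methylbutyl]-2,4,6-trimethoxybenzaldehyde | C=C1CC[C@@H]([C@H](CC(C)C)c3c(OC)c(C=O)c(OC)cc3OC)[C@]2(C)CC[C@@H](C(C)(C)O)C[C@@H]12
F6 | step 10 | 3,5-bis(methoxymethoxy)phenol | COCOc1cc(O)cc(OCOC)c1
F7 | step 10 | 3,5-bis(methoxymethoxy)phenyl N,N-diethylcarbamate | CCN(CC)C(=O)Oc1cc(OCOC)cc(OCOC)c1
F8 | step 10 | 2-[(1S)-1-(11-hydroxyeudesm-4(15)-en-1β-yl)-3-methylbutyl]-3,5-bis(methoxymethoxy)phenol | C=C1CC[C@@H]([C@H](CC(C)C)c3c(O)cc(OCOC)cc3OCOC)[C@]2(C)CC[C@@H](C(C)(C)O)C[C@@H]12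
F9 | step 10 | 1β-[(1S)-3-methyl-1-[2,4,6-tris(methoxymethoxy)phenyl]butyl]eudesm-4(15)-en-11-ol | C=C1CC[C@@H]([C@H](CC(C)C)c3c(OCOC)cc(OCOC)cc3OCOC)[C@]2(C)CC[C@@H](C(C)(C)O)C[C@@H]12
F10 | step 10 | 1β-[(1S)-1-[3,5-dibromo-2,4,6-tris(methoxymethoxy)phenyl]-3-methylbutyl]eudesm-4(15)-en-11-ol | C=C1CC[C@@H]([C@H](CC(C)C)c3c(OCOC)c(Br)c(OCOC)c(Br)c3OCOC)[C@]2(C)CC[C@@H](C(C)(C)O)C[C@@H]12
F11 | step 10 | macrocarpal H tris(methoxymethyl) ether | C=C1CC[C@@H]([C@H](CC(C)C)c3c(OCOC)c(C=O)c(OCOC)c(C=O)c3OCOC)[C@]2(C)CC[C@@H](C(C)(C)O)C[C@@H]12
A1 | alternative 1 | isobutyl-substituted ortho-quinone methide of the diformylated ring C | CC(C)CC=C1C(=O)C(C=O)=C(O)C(C=O)=C1O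
A2 | alternative 1 | (+)-hedycaryol, (E,E)-germacra-1(10),4-dien-11-ol | C1C[C@@H](C(C)(C)O)C/C=C(\C)CC/C=C1\C
A3 | alternative 2 | 4-(tert-butyldimethylsilyloxy)-15-noreudesma-1,3-dien-11-ol | C1(O[Si](C)(C)C(C)(C)C)=CC=C[C@]2(C)CC[C@@H](C(C)(C)O)C[C@@H]12
A4 | alternative 2 | 3-methyl-1-(2,4,6-trimethoxyphenyl)butan-1-ol | CC(C)CC(O)c1c(OC)cc(OC)cc1OC
A5 | alternative 3 | 2-[(1S,2S,4R)-4-(2-hydroxypropan-2-yl)-1-methyl-2-(prop-1-en-2-yl)cyclohexyl]acetaldehyde | CC(=C)[C@@H]1C[C@@H](CC[C@@]1(C)CC=O)C(C)(C)O
A6 | alternative 3 | 1β-[(1S)-3-methyl-1-(2,4,6-trimethoxyphenyl)butyl]eudesm-4(15)-ene-2,11-diol | C=C1CC(O)[C@@H]([C@H](CC(C)C)c3c(OC)cc(OC)cc3OC)[C@]2(C)CC[C@@H](C(C)(C)O)C[C@@H]12
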